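**Retrosynthetic overview**
1. The strategy rests on the oxepine ring of the 2,5-dihydro-1-benzoxepine: the five atoms O1–C2H2–C3(CH3)=C4H–C5H2 that span the arene carbons C9a and C5a are, atom for atom, 2-methyl-2-vinyloxirane (O, CH2, C(CH3), CH=, =CH2).
2. Last disconnections: the four MOM ethers, then the C7–C(=O) bond (C7 aryllithium between the two MOM ethers plus the Weinreb amide of MOM-protected dihydrocaffeic acid).
3. Key disconnection: C9a–O1 and C5–C5a, a [5+2] ring-expanding annulation of 3,5-bis(methoxymethoxy)benzyne with isoprene monoxide.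
4. The aryne precursor comes from phloroglucinol by bis-MOM protection, carbamate-directed ortho-silylation and exchange of the carbamate for a triflate.
5. Ring order: both benzene rings are bought (phloroglucinol, dihydrocaffeic acid); the oxepine is the only ring made (step 6).

Key step: step 6

Assumption: the target has no stereogenic centre, and its only ring alkene (C3=C4) is fixed cis by the seven-membered ring, so the molecule is achiral; no enantiocontrol is needed and racemic isoprene monoxide is used.

**Route**

Step 1
Reactants: 1 phloroglucinol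
Product: 2 3,5-bis(methoxymethoxy)phenol
Conditions: MOMCl (2.0 equiv), i-Pr2NEt, CH2Cl2/DMF, 0 °C → rt
Reagents that add atoms: chloromethyl methyl ether, COCCl
Why: O-alkylation of the phenoxide (Williamson type) with two equivalents of MOMCl should give the bis-ether as the main part of a statistical mixture, from which the mono- and tris-ethers are separated by chromatography and the mono-ether is re-submitted.

Step 2
Reactants: 2 3,5-bis(methoxymethoxy)phenol
Product: 3 3,5-bis(methoxymethoxy)phenyl N,N-diethylcarbamate
Conditions: Et2NCOCl, K2CO3, MeCN, reflux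
Reagents that add atoms: diethylcarbamoyl chloride, CCN(CC)C(Cl)=O
Why: O-carbamoylation of the phenol under mild base, to which the MOM acetals are inert, installs the strongest oxygen-based directing group for metalation.

Step 3
Reactants: 3 3,5-bis(methoxymethoxy)phenyl N,N-diethylcarbamate
Product: 5 3,5-bis(methoxymethoxy)-2-(trimethylsilyl)phenyl N,N-diethylcarbamate, via aryllithium 4 (not isolated)
Conditions: s-BuLi, TMEDA, THF, −78 °C; then TMSCl, −78 °C → rt
Reagents that add atoms: chlorotrimethylsilane, C[Si](C)(C)Cl
Why: Directed ortho-metalation (Snieckus type): the carbamate carbonyl and the adjacent MOM ether together hold s-BuLi·TMEDA, so the proton at C2 between them should be removed in preference to the C4 proton between the two MOM ethers, and silylation at −78 °C precedes any anionic ortho-Fries shift.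

Step 4
Reactants: 5 3,5-bis(methoxymethoxy)-2-(trimethylsilyl)phenyl N,N-diethylcarbamate
Product: 6 3,5-bis(methoxymethoxy)-2-(trimethylsilyl)phenol
Conditions: LiAlH4, THF, 0 °C → rt; aqueous NaOH work-up
Reagents that add atoms: none
Why: Reductive cleavage of the aryl carbamate (hydride addition to the carbonyl and loss of the phenoxide) should free the phenol, while MOM ethers and the aryl–silicon bond are inert to LiAlH4.

Step 5
Reactants: 6 3,5-bis(methoxymethoxy)-2-(trimethylsilyl)phenol
Product: 7 3,5-bis(methoxymethoxy)-2-(trimethylsilyl)phenyl trifluoromethanesulfonate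
Conditions: PhNTf2, Et3N, DMAP (cat.), CH2Cl2, rt
Reagents that add atoms: N-phenylbis(trifluoromethanesulfonimide), O=S(=O)(N(c1ccccc1)S(=O)(=O)C(F)(F)F)C(F)(F)F
Why: O-sulfonylation of the phenol with the mild triflyl donor PhNTf2 should give the Kobayashi-type ortho-silyl aryl triflate without touching the MOM acetals or the C–Si bond.

Step 6
Reactants: 7 3,5-bis(methoxymethoxy)-2-(trimethylsilyl)phenyl trifluoromethanesulfonate; 8 2-methyl-2-vinyloxirane (racemic)
Product: 11 6,8-bis(methoxymethoxy)-3-methyl-2,5-dihydro-1-benzoxepine, via aryne 9 (not isolated), via oxiranium zwitterion 10 (not isolated)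
Conditions: TBAT (1.5 equiv), 8 (10 equiv), toluene, 50 °C, slow addition of 7
Reagents that add atoms: none
Why: Proposed new method: fluoride releases 3,5-bis(methoxymethoxy)benzyne 9 from 7; the oxirane oxygen of 8 adds to the aryne carbon remote from the flanking MOM ether (the former C–OTf carbon, future C9a) and leaves the aryl anion on the carbon next to that MOM ether (future C5a); in zwitterion 10 the atoms C5a(−)–C9a–O(+)–C3–C4=C5 form a six-membered array, and the anion attacks the vinyl terminus while the strained tertiary-allylic C3–O bond breaks (charge-accelerated Claisen-type, formally SN2′, shift), which makes C9a–O1 and C5–C5a. The closest known reaction types are the aza-Claisen ring expansion of zwitterions formed from arynes and small vinyl-substituted aza-heterocycles, and aryne insertion into cyclic ethers and epoxides through oxonium zwitterions; an oxiranium version that ends in a seven-membered ether has not been shown. The oxepine ring is closed by 3→7 ring expansion through a six-membered transition state and not by end-to-end closure of a chain, so the C3=C4 alkene is cis and trisubstituted by construction. No stereocentre is formed, so the racemic epoxide suffices. Two selectivities are needed: oxygen must bond at C9a, which the inductive distortion of the 3-alkoxyaryne secures, and the anion must take the vinyl terminus rather than an oxirane carbon (dihydrobenzofuran), which is secured because backside attack on either ring carbon is out of reach for the ortho anion and the tertiary carbon is fully substituted. A non-acidic solvent and excess epoxide are chosen so that proton transfer to the aryl anion, prior ionisation of the oxiranium and aryne self-reaction are held back.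

Step 7
Reactants: 12 3-(3,4-dihydroxyphenyl)propanoic acid
Product: 13 3-(3,4-dihydroxyphenyl)-N-methoxy-N-methylpropanamide
Conditions: MeNHOMe·HCl, EDC·HCl, HOBt (cat.), N-methylmorpholine, DMF, 0 °C → rt
Reagents that add atoms: N,O-dimethylhydroxylamine hydrochloride, CNOC.Cl
Why: Carbodiimide-mediated amide coupling should proceed without catechol protection because the amine outcompetes the phenolic hydroxyls for the activated ester.

Step 8
Reactants: 13 3-(3,4-dihydroxyphenyl)-N-methoxy-N-methylpropanamide
Product: 14 3-[3,4-bis(methoxymethoxy)phenyl]-N-methoxy-N-methylpropanamide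
Conditions: MOMCl (2.5 equiv), i-Pr2NEt, CH2Cl2, 0 °C → 40 °C
Reagents that add atoms: chloromethyl methyl ether, COCCl
Why: O-alkylation of both catechol hydroxyls with MOMCl and Hünig's base is standard, and the Weinreb amide is inert to these conditions.

Step 9
Reactants: 11 6,8-bis(methoxymethoxy)-3-methyl-2,5-dihydro-1-benzoxepine; 14 3-[3,4-bis(methoxymethoxy)phenyl]-N-methoxy-N-methylpropanamide
Product: 17 1-[6,8-bis(methoxymethoxy)-3-methyl-2,5-dihydro-1-benzoxepin-7-yl]-3-[3,4-bis(methoxymethoxy)phenyl]propan-1-one, via 7-lithiobenzoxepine 15 (not isolated), via tetrahedral lithium adduct 16 (not isolated)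
Conditions: n-BuLi (1.1 equiv), TMEDA, THF, −20 → 0 °C; then 14, −78 °C → rt; H2O
Reagents that add atoms: none
Why: Directed ortho-metalation at C7, the ring position flanked by two cooperating MOM ethers, followed by Weinreb ketone synthesis, in which the chelated tetrahedral adduct prevents over-addition and releases the ketone on work-up.

Step 10
Reactants: 17 1-[6,8-bis(methoxymethoxy)-3-methyl-2,5-dihydro-1-benzoxepin-7-yl]-3-[3,4-bis(methoxymethoxy)phenyl]propan-1-one
Product: 18 1-(6,8-dihydroxy-3-methyl-2,5-dihydro-1-benzoxepin-7-yl)-3-(3,4-dihydroxyphenyl)propan-1-one (target)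
Conditions: 3 M HCl (aq)/MeOH–THF, rt → 40 °C
Reagents that add atoms: none
Why: Acid-catalysed acetal exchange with methanol should remove all four aryl MOM ethers, and dilute acid at moderate temperature is chosen so that the trisubstituted alkene and the allylic aryl ether of the oxepine are not protonated or ionised.

**Compound list**
1 | phloroglucinol (benzene-1,3,5-triol) | Oc1cc(O)cc(O)c1 | starting material
2 | 3,5-bis(methoxymethoxy)phenol | COCOc1cc(O)cc(OCOC)c1 | intermediate
3 | 3,5-bis(methoxymethoxy)phenyl N,N-diethylcarbamate | CCN(CC)C(=O)Oc1cc(OCOC)cc(OCOC)c1 | intermediate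
4 | 2-lithio-3,5-bis(methoxymethoxy)phenyl N,N-diethylcarbamate (not isolated) | CCN(CC)C(=O)Oc1cc(OCOC)cc(OCOC)c1[Li] | intermediate
5 | 3,5-bis(methoxymethoxy)-2-(trimethylsilyl)phenyl N,N-diethylcarbamate | CCN(CC)C(=O)Oc1cc(OCOC)cc(OCOC)c1[Si](C)(C)C | intermediate
6 | 3,5-bis(methoxymethoxy)-2-(trimethylsilyl)phenol | COCOc1cc(O)c([Si](C)(C)C)c(OCOC)c1 | intermediate
7 | 3,5-bis(methoxymethoxy)-2-(trimethylsilyl)phenyl trifluoromethanesulfonate | COCOc1cc(OCOC)c([Si](C)(C)C)c(OS(=O)(=O)C(F)(F)F)c1 | intermediate
8 | 2-methyl-2-vinyloxirane (isoprene monoxide, racemic) | CC1(C=C)CO1 | starting material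
9 | 3,5-bis(methoxymethoxy)benzyne (not isolated) | COCOC1=CC(OCOC)=CC#C1 | intermediate
10 | 1-aryl-2-methyl-2-vinyloxiranium ortho-aryl anion zwitterion (not isolated) | COCOc1cc(OCOC)[c-]c([O+]2CC2(C)C=C)c1 | intermediate
11 | 6,8-bis(methoxymethoxy)-3-methyl-2,5-dihydro-1-benzoxepine | CC1=CCc2c(cc(OCOC)cc2OCOC)OC1 | intermediate
12 | 3-(3,4-dihydroxyphenyl)propanoic acid (dihydrocaffeic acid) | OC(=O)CCc1ccc(O)c(O)c1 | starting material
13 | 3-(3,4-dihydroxyphenyl)-N-methoxy-N-methylpropanamide | CON(C)C(=O)CCc1ccc(O)c(O)c1 | intermediate
14 | 3-[3,4-bis(methoxymethoxy)phenyl]-N-methoxy-N-methylpropanamide | CON(C)C(=O)CCc1ccc(OCOC)c(OCOC)c1 | intermediate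
15 | 7-lithio-6,8-bis(methoxymethoxy)-3-methyl-2,5-dihydro-1-benzoxepine (not isolated) | CC1=CCc2c(cc(OCOC)c([Li])c2OCOC)OC1 | intermediate
16 | lithium alkoxide of the tetrahedral Weinreb adduct (not isolated) | CC1=CCc2c(cc(OCOC)c(C(O[Li])(CCc3ccc(OCOC)c(OCOC)c3)N(C)OC)c2OCOC)OC1 | intermediate
17 | 1-[6,8-bis(methoxymethoxy)-3-methyl-2,5-dihydro-1-benzoxepin-7-yl]-3-[3,4-bis(methoxymethoxy)phenyl]propan-1-one | CC1=CCc2c(cc(OCOC)c(C(=O)CCc3ccc(OCOC)c(OCOC)c3)c2OCOC)OC1 | intermediate
18 | 1-(6,8-dihydroxy-3-methyl-2,5-dihydro-1-benzoxepin-7-yl)-3-(3,4-dihydroxyphenyl)propan-1-one | CC1=CCc2c(cc(O)c(C(=O)CCc3ccc(O)c(O)c3)c2O)OC1 | target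

**Step count and risks**

Total steps: 10. Longest linear sequence: 8 (steps 1–6, 9, 10, from phloroglucinol); the side-chain branch (steps 7, 8) joins at step 9.

Steps most likely to fail:

1. Step 6 (proposed new method). The oxirane oxygen may be too weak a nucleophile to capture the aryne before the aryne is consumed by fluoride, by the product or by itself. The oxiranium zwitterion may also ionise at the tertiary allylic C–O bond and collapse by five-membered ring closure, or be quenched by proton transfer and opened by an external nucleophile. The fallback uses known chemistry, sets out from phenol 2 and replaces steps 2–6. Phenol 2 is O-allylated (allyl bromide, K2CO3, acetone) to 1-(allyloxy)-3,5-bis(methoxymethoxy)benzene F1. Aromatic Claisen rearrangement (N,N-diethylaniline, 190 °C) should give 2-allyl-3,5-bis(methoxymethoxy)phenol F2 as the only isomer, because the two ortho positions are equivalent. O-Alkylation with 3-chloro-2-methylpropene (K2CO3, NaI, DMF) gives 2-allyl-3,5-bis(methoxymethoxy)-1-[(2-methylprop-2-en-1-yl)oxy]benzene F3. Ring-closing metathesis (Grubbs second-generation catalyst, CH2Cl2, 40 °C) then forms the C3=C4 bond and returns to the route at 11.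

2. Step 9. The doubly ortho-substituted aryllithium may act as a base toward the α-methylene of the amide instead of adding to it, which returns 11. A long metalation time also invites deprotonation at the benzylic–allylic C5 methylene, followed by ring opening through loss of the phenoxide. The fallback sets out from 14 and 11. Amide 14 is reduced with DIBAL-H (THF, −78 °C) to 3-[3,4-bis(methoxymethoxy)phenyl]propanal F4. The much more electrophilic aldehyde is added at −78 °C to aryllithium 15, generated from 11 with a short metalation time, to give 1-[6,8-bis(methoxymethoxy)-3-methyl-2,5-dihydro-1-benzoxepin-7-yl]-3-[3,4-bis(methoxymethoxy)phenyl]propan-1-ol F5. Oxidation with Dess–Martin periodinane (NaHCO3, CH2Cl2) returns to the route at 17.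

3. Step 3. Metalation may divide between C2 (wanted) and C4 between the two MOM ethers, and the lithiated carbamate may undergo the anionic ortho-Fries shift before it is silylated. The fallback sets out from phenol 2 and replaces steps 2–4. Bromination ortho to the free hydroxyl (NBS, CH2Cl2, −78 °C, hydrogen-bond delivery; any para isomer is removed here) gives 2-bromo-3,5-bis(methoxymethoxy)phenol F6. O-Silylation with hexamethyldisilazane (THF, reflux) gives [2-bromo-3,5-bis(methoxymethoxy)phenoxy]trimethylsilane F7. Bromine–lithium exchange with n-BuLi (THF, −78 °C) forms [2-lithio-3,5-bis(methoxymethoxy)phenoxy]trimethylsilane F8, which should undergo 1,3 O→C silyl migration (retro-Brook rearrangement). Aqueous work-up returns to the route at 6.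

**Further compounds**
F1 | step 6 | 1-(allyloxy)-3,5-bis(methoxymethoxy)benzene | C=CCOc1cc(OCOC)cc(OCOC)c1
F2 | step 6 | 2-allyl-3,5-bis(methoxymethoxy)phenol | C=CCc1c(O)cc(OCOC)cc1OCOC
F3 | step 6 | 2-allyl-3,5-bis(methoxymethoxy)-1-[(2-methylprop-2-en-1-yl)oxy]benzene | C=CCc1c(OCC(C)=C)cc(OCOC)cc1OCOC
F4 | step 9 | 3-[3,4-bis(methoxymethoxy)phenyl]propanal | O=CCCc1ccc(OCOC)c(OCOC)c1
F5 | step 9 | 1-[6,8-bis(methoxymethoxy)-3-methyl-2,5-dihydro-1-benzoxepin-7-yl]-3-[3,4-bis(methoxymethoxy)phenyl]propan-1-ol (racemic) | CC1=CCc2c(cc(OCOC)c(C(O)CCc3ccc(OCOC)c(OCOC)c3)c2OCOC)OC1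
F6 | step 3 | 2-bromo-3,5-bis(methoxymethoxy)phenol | COCOc1cc(O)c(Br)c(OCOC)c1
F7 | step 3 | [2-bromo-3,5-bis(methoxymethoxy)phenoxy]trimethylsilane | COCOc1cc(O[Si](C)(C)C)c(Br)c(OCOC)c1
F8 | step 3 | [2-lithio-3,5-bis(methoxymethoxy)phenoxy]trimethylsilane | COCOc1cc(O[Si](C)(C)C)c([Li])c(OCOC)c1
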